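It is easy to take the catalyst charged for the catalyst at work, but in these flasks it enters as precatalyst, and free catalyst is lost in pairs.

    second substrate + partner + free catalyst → free catalyst + second product (k1 = 28000 M⁻² s⁻¹)
    partner + precatalyst → free catalyst + spent reagent (k2 = 1.4 M⁻¹ s⁻¹)
    starting material + partner → uncatalysed product (k3 = 1.1 M⁻¹ s⁻¹)
    2 free catalyst → spent catalyst (k4 = 2000 M⁻¹ s⁻¹)
    starting material + partner + free catalyst → free catalyst + target (k5 = 27000 M⁻² s⁻¹)

| flask | starting material | partner | second substrate | precatalyst | time | remark |
|---|---|---|---|---|---|---|
| birch | 0.050 M | 0.0650 M | 0.0500 M | 50 µM | 50 s | everything together at the start |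
| cedar | 0.050 M | 0.0650 M (fed, over 40 s) | 0.0500 M | 50 µM | 50 s | all else is in the flask from the start; the feed brings no volume worth counting |
| alder | 0.050 M (fed, over 10 s) | 0.0650 M | 0.0500 M | 50 µM | 50 s | all else is in the flask from the start; the feed brings no volume worth counting |
| elm | 0.050 M (fed, over 40 s) | 0.0650 M | 0.0500 M | 50 µM | 50 s | all else is in the flask from the start; the feed brings no volume worth counting |

- the best flask by share of target in target plus uncatalysed product; "all alike" if 1.5 percentage points covers them all (birch / cedar / alder / elm / all alike)
- share of target in target plus uncatalysed product at the end, birch
- share of target in target plus uncatalysed product at the end, cedar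
- share of target in target plus uncatalysed product at the end, alder
- share of target in target plus uncatalysed product at the end, elm

I have to choose how to charge the next run, so I turn the constants into levels and times. Target and uncatalysed product form from the same pair of reactants, so the ratio of their rates at any moment, the selectivity factor, is C/b. Here C is the free catalyst level and b is the break-even level, the uncatalysed constant over the catalysed one, 40.7 µM.

At the charges, precatalyst releases free catalyst at a rate r of 4.55 µM s⁻¹. If that rate held, free catalyst would stop rising at a ceiling c, the root of r over twice the loss constant, which is 33.7 µM, and its rise would take about 7.41 s. At that level target would take 45.3 % of what forms, and I call c/(c+b) the ceiling share. The release falls as partner and precatalyst are used, and a real flask starts from no free catalyst, so I expect the shares to stand below it.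

In birch the uncatalysed step alone halves starting material in 9.7 s, against that rise of 7.41 s, so I hold starting material back. The quick addition of 10 s covers the rise, whereas the slow addition of 40 s outlasts the precatalyst's release time of 11.0 s. Feeding partner instead lowers the ceiling, to 23.8 µM at half its charge, so partner stays in the flask. I charge alder. My reckoning gives a bound, not a figure for each flask.

The forecast also picks alder, with 22.5 % for birch, 24.5 % for cedar, 27.5 % for alder and 24.5 % for elm. Its ground is that “a short feed (alder) holds it back just until the catalyst peaks”.

The simulation gives alder as best: birch 22.5 %, cedar 20.2 %, alder 27.0 %, elm 25.1 %, and each forecast figure stands within its tolerance. Alder's share lies below its ceiling share of 45.3 %. The neighbour of alder with 30.0 µM of precatalyst has a ceiling of 26.1 µM and so a ceiling share of 39.1 %, lower than alder's. That charge lies below 32.7 µM, the nearest amount at which alder's share has moved 5 points, so the forecast's 27.5 % for alder is not what this charge gives: this neighbour ends at 21.0 %.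

The constants used here come from no measurement; the rest is arithmetic.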